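Atom numbers follow the target 27: lactone O1, C2–C6; side chain C7, C8; flavanone atoms primed.

## Analysis of the target

Target 27 joins a 5-hydroxy-5,6-dihydro-2H-pyran-2-one (O1, C2–C6) through a two-carbon chain (C7, C8) to C6' of a 5,7-dihydroxyflavanone, and C8 is a diarylmethine that also carries a phenyl group. There are five stereocentres: a contiguous tetrad C5 (S), C6 (R), C7 (R), C8 (S) and the isolated C2' (S). Within the tetrad the oxygens on C5, C6 and C7 are all syn along the chain (O5 is cis to the side chain on the lactone ring), and C7/C8 have the relationship that becomes trans once C6, C7, C8 and O7' are tied into a six-membered ring. C2' is too far from the tetrad to be directed by it. The conjugated lactone rules out hydrogenolysis and base (conjugate addition, ring opening, translactonization to a butenolide once O5 is free). The flavanone epimerizes at C2' by base-induced ring opening, ring A is an electron-rich phloroglucinol nucleus, and C8–H is doubly benzylic. The hard part is the C7–C8 bond: it links two stereocentres, one of them a hindered diarylmethine between two ortho oxygens, and must be made with absolute control. The strategy rests on C8 sitting on C6' between O5' and O7' and next to the oxygenated C7. An ortho-quinone methide of ring A (C8 as methide carbon) and an α-alkoxy ester enolate (C6, C7) are its two halves, and their union closes a temporary dihydrocoumarin. O5' and O7' both end as free phenols and C6' lies on the local symmetry axis of ring A, so it does not matter which of them enters the temporary lactone or at which free ring position ring C is fused.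

## Retrosynthetic reasoning

**27 to 26.** The last operation removes protecting groups only. Because of the enoate, the three benzyl ethers (O5', O7', O7) and the methoxymethyl acetal on O5 of 26 are chosen to fall together to a Lewis acid at low temperature. Acid, not base or hydrogen, is what the lactone and the flavanone tolerate.

**26 to 25, then 23 and 24.** The C3=C4 bond of 26 is cut by a ring-closing metathesis transform to the acrylate 25, and the ester bond O1–C2 to the secondary alcohol 23 and acryloyl chloride 24. This puts the carbonyl at C2 and the alkene in conjugation with no redox adjustment, and the ring can only hold the cis alkene. The forward steps must acylate a hindered hydroxyl and close a six-membered ring between an acrylate and an allylic-ether alkene.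

**23 to 20, 19, then 17 and 18, and 17 to 16.** Ring C is cut at C4'–C4a' (intramolecular Friedel–Crafts acylation of acid 20 through mixed anhydride 21) and at O1'–C2' (Mitsunobu etherification of phenol 17 with the (R)-hydroxy ester 18, giving ester 19). Phenol 17 comes from silyl ether 16.
- Ring C is not made by cinnamoylation and oxa-Michael closure, because that would leave C2' uncontrolled and reversible. Ester 18 brings the centre enantiopure and delivers it by inversion.
- No regiocontrol is needed: with both ortho oxygens benzylated, the two free positions of ring A in 20 are equivalent.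
- Ring C is placed after all hydride steps, which its ketone would not survive, and before the lactone, because the ester hydrolysis leading to 20 would not spare an acrylate or an enoate.

**16 to 12 and 14.** The C5–C6 bond is cut to the α-benzyloxy aldehyde 12 and the (Z)-γ-alkoxyallylborane 15, made in the flask from allyl ether 14 (from alcohol 13). One step forms the bond, sets C5 and C6 syn, leaves O5 protected and O6 free for the acrylate, and supplies the terminal alkene for metathesis. The needed syn relationship of O6 to O7 is the anti-Felkin sense, so the forward reaction must be reagent-controlled: 15 has to attack the re face of 12.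

**12 to 11, 10 and 9.** Aldehyde 12 is the opened, O7'-benzylated and reoxidized form of dihydrocoumarin 9 (oxidation of alcohol 11, benzylation of the phenol of diol 10, hydride reduction of 9). The lactone stores C6 at the acid level and keeps one ortho oxygen occupied. It is not needed to tell the two ortho oxygens apart, since the benzylation that gives 11 makes ring A symmetric.

**9 to 4 and 5.** The C7–C8 bond and the ester bond O7'–C6 are cut together, a formal [4+2] retron leading to quinone methide 7 and the enolate of benzyloxyacetyl chloride 5. This is the place to cut because it makes the hardest bond first, from two simple pieces. Quinone methide 7 is planar, so its precursor 4 can be racemic. It must be released from 4 under basic conditions through carbonate 6. A chiral carbene has to fix C8, and C7 is then corrected thermodynamically from the cis lactone 8 to the trans lactone 9.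

**4 to 3, 2 and 1.** Benzhydrol 4 comes from ketone 3 by hydride reduction, 3 from 2 by benzylation of one of two equivalent hydroxyls, and 2 from 1 by silylation of the para hydroxyl. One ortho hydroxyl stays free to become the quinone methide oxygen, the other is blocked so that only one quinone methide can form, and the para oxygen carries a group that can be removed alone later.

## Alternatives that were turned down

**Alternative 1:** The disconnection is O1–C2 of a pyranone whose ring atoms come from a furan on the C6 carbinol (furyl carbinol A1). In the forward key step, oxidative ring expansion of the furan by an electrophilic bromine source in buffered aqueous solvent gives the pyranone lactol A2.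
- For: the ring expansion is dependable and keeps the C6 configuration. C6 could be set beforehand by a chelation-controlled addition, which is matched for the O6/O7 syn relationship. On this point it is stronger than the reagent-controlled, mismatched allylboration used here.
- Against: A2 has the wrong oxidation pattern, a ketone at C5 and a lactol at C2. The lactol must be oxidized and the C5 ketone reduced. Small hydrides are expected to give the alcohol trans to the C6 substituent, so the cis arrangement of 27 would need an inversion. That reduction must also spare the flavanone ketone, and the aryl acetates of A2 are labile.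
- Comparison: the chosen route reaches the lactone in three steps from 12 with C5 and C6 set together at the final oxidation level. Alternative 1 forms no carbon–carbon bond in its key step and leaves C7–C8 unsolved.

**Alternative 2:** The disconnection is C5–C6 and O1–C2, leading to aldehyde A3 and the oxygenated diene A4. In the forward key step, a Lewis-acid-promoted hetero-Diels–Alder reaction gives the dihydropyranone A5.
- For: one step builds the ring and both C5 and C6. Chelation through the C7 benzyl ether gives the needed O6/O7 syn sense and the endo mode gives cis C5/C6. For this ring it is shorter and stereochemically better matched than allylboration, acylation and metathesis.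
- Against: A5 has its carbonyl at C4 and an enol ether at C2–C3. Reaching the 2-pyranone needs a 1,3-carbonyl transposition (reduction at C4, allylic rearrangement to a C2 acetal, oxidation), about three more steps. A3 already carries the flavanone, whose ketone and peri ether offer a second chelation site and compete in the C4 reduction. The C5 benzoate must finally be removed under basic or reductive conditions that the enoate lactone and C2' do not tolerate.
- Comparison: overall the pyranone comes later and with more risk than by the allylboration route, whose product 16 already has the final oxidation pattern. C7–C8 is again presupposed.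

**Alternative 3:** The disconnection is C4'–C4a' of ring C, leading to acid A6. In the forward key step, carboxyl activation as a mixed anhydride and intramolecular acylation gives A7, the fully silylated form of 27.
- For: the closure needs no regiocontrol on the symmetric ring and takes C2' from an enantiopure building block. On this point it is as strong as the chosen route, which forms the same bond in step 13.
- Against: as the organizing step it comes last, on the complete lactone. The two aryl silyl ethers beside the reacting position are bulkier and poorer donors than alkyl ethers. The acid set free can ionize the benzylic C2'–O bond or strip silyl groups. Four silyl ethers must then be removed with a fluoride source, a basic reagent that threatens the enoate lactone and the flavanone.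
- Comparison: the chosen route closes ring C earlier, on benzyl ethers, before the lactone exists, and ends with an acidic deprotection. It spends its key step on C7–C8, which Alternative 3 does not address.

Key step: step 4

## Route

Remark: the sense of induction of the triazolium catalyst with the new enolate is assigned by analogy with azolium-enolate additions to oxodienes. If it proves opposite, the mirror-image catalyst (from the other commercial cis-1-amino-2-indanol) is used and nothing else changes.

Step 1
Reactants: 1 2,4,6-trihydroxybenzophenone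
Product: 2 (2,6-dihydroxy-4-{[tri(propan-2-yl)silyl]oxy}phenyl)(phenyl)methanone
Conditions: iPr3SiCl (1.05 equiv), imidazole, DMF, 0 °C → rt
Reagents that add atoms: chlorotri(propan-2-yl)silane, CC(C)[Si](Cl)(C(C)C)C(C)C
Why: Selective O-silylation; the para hydroxyl is the most acidic and the only one not flanked by the benzoyl group, and the bulky silyl chloride should not reach the ortho hydroxyls.

Step 2
Reactants: 2 (2,6-dihydroxy-4-{[tri(propan-2-yl)silyl]oxy}phenyl)(phenyl)methanone
Product: 3 [2-(benzyloxy)-6-hydroxy-4-{[tri(propan-2-yl)silyl]oxy}phenyl](phenyl)methanone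
Conditions: BnOH (1.05 equiv), PPh3, DIAD, THF, 0 °C → rt
Reagents that add atoms: benzyl alcohol, OCc1ccccc1
Why: Mitsunobu O-alkylation of an acidic ortho-acyl phenol under neutral conditions that spare the aryl silyl ether; after the first benzylation the remaining hydroxyl is locked in a hydrogen bond to the carbonyl, so mono-alkylation should prevail.

Step 3
Reactants: 3 [2-(benzyloxy)-6-hydroxy-4-{[tri(propan-2-yl)silyl]oxy}phenyl](phenyl)methanone
Product: 4 (±)-3-(benzyloxy)-2-[hydroxy(phenyl)methyl]-5-{[tri(propan-2-yl)silyl]oxy}phenol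
Conditions: NaBH4, THF/MeOH (9:1), 0 °C → rt; pH 7 buffer work-up; used without chromatography
Reagents that add atoms: none
Why: Borohydride reduction of an ortho-hydroxybenzophenone to the benzhydrol; low temperature and neutral work-up avoid ionization of this electron-rich ortho-hydroxybenzyl alcohol, and the new centre need not be controlled because step 4 destroys it.

Step 4
Reactants: 4 (±)-3-(benzyloxy)-2-[hydroxy(phenyl)methyl]-5-{[tri(propan-2-yl)silyl]oxy}phenol; 5 benzyloxyacetyl chloride
Product: 9 (3R,4S)-3,5-bis(benzyloxy)-4-phenyl-7-{[tri(propan-2-yl)silyl]oxy}-3,4-dihydro-2H-chromen-2-one, via aryl tert-butyl carbonate 6 (not isolated), via ortho-quinone methide 7 (not isolated), via cis-lactone 8 (not isolated)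
Conditions: Boc2O (1.05 equiv), Cs2CO3 (3 equiv), THF, −20 °C; then (5aR,10bS)-2-mesityl-5a,10b-dihydro-4H,6H-indeno[2,1-b][1,2,4]triazolo[4,3-d][1,4]oxazin-2-ium tetrafluoroborate (10 mol %) and 5 (2 equiv, slow addition), −20 °C → rt; then DBU (0.2 equiv), rt
Reagents that add atoms: none
Why: Proposed new method: carbonate transfer to the phenol gives 6, whose carbonate migrates to the benzylic oxygen and leaves in a 1,4-elimination, so both enantiomers of 4 converge on the planar quinone methide 7; the carbene is acylated by 5 and deprotonated to an α-benzyloxy azolium enolate, which adds through carbon to the methide carbon (C7–C8, driven by rearomatization), after which the phenoxide attacks the acyl azolium carbon and releases the carbene (O7'–C6). The closest known reaction type is the carbene-catalysed formal [4+2] annulation of ortho-quinone methides with ketenes or other azolium enolates to 3,4-dihydrocoumarins; new here are the α-alkoxy enolate made from an acid chloride and the carbonate route to the quinone methide in the same flask. The lactone ring closes in a 6-exo-trig acyl substitution. C8 is controlled by the catalyst: the indane wall of the triazolium shields one enolate face, and the benzyloxy group next to the methide carbon forces the phenyl group of 7 to the carbonyl side, so a single methide geometry meets a single enolate face. C7 is controlled by thermodynamics: the addition is expected to give the cis lactone 8 first, and DBU epimerizes the acidic α-alkoxy lactone position to the trans isomer 9, in which benzyloxy and phenyl are anti. The step needs C-alkylation of the enolate ahead of ketene dimerization and of O-acylation of the phenoxide, which the high electrophilicity of the methide carbon and slow addition of 5 should secure, and it needs a single quinone methide, which the benzyl ether on the second ortho oxygen of 4 guarantees.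

Step 5
Reactants: 9 (3R,4S)-3,5-bis(benzyloxy)-4-phenyl-7-{[tri(propan-2-yl)silyl]oxy}-3,4-dihydro-2H-chromen-2-one
Product: 10 (2R,3S)-2-(benzyloxy)-3-[2-(benzyloxy)-6-hydroxy-4-{[tri(propan-2-yl)silyl]oxy}phenyl]-3-phenylpropan-1-ol
Conditions: LiBH4, THF, 0 °C
Reagents that add atoms: none
Why: Hydride reduction of an aryl ester (lactone) to the primary alcohol and the phenol; the activated lactone should react at 0 °C without loss of the benzyl or aryl silyl ethers, and the intermediate aldehyde is reduced faster than it can epimerize at C7.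

Step 6
Reactants: 10 (2R,3S)-2-(benzyloxy)-3-[2-(benzyloxy)-6-hydroxy-4-{[tri(propan-2-yl)silyl]oxy}phenyl]-3-phenylpropan-1-ol
Product: 11 (2R,3S)-2-(benzyloxy)-3-[2,6-bis(benzyloxy)-4-{[tri(propan-2-yl)silyl]oxy}phenyl]-3-phenylpropan-1-ol
Conditions: BnBr (1.1 equiv), K2CO3, acetone, 40 °C
Reagents that add atoms: benzyl bromide, BrCc1ccccc1
Why: Williamson etherification selective for the phenol, the only hydroxyl that carbonate deprotonates; with both ortho oxygens benzylated, ring A becomes symmetric, so the later closure of ring C needs no regiocontrol.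

Step 7
Reactants: 11 (2R,3S)-2-(benzyloxy)-3-[2,6-bis(benzyloxy)-4-{[tri(propan-2-yl)silyl]oxy}phenyl]-3-phenylpropan-1-ol
Product: 12 (2R,3S)-2-(benzyloxy)-3-[2,6-bis(benzyloxy)-4-{[tri(propan-2-yl)silyl]oxy}phenyl]-3-phenylpropanal
Conditions: Dess–Martin periodinane, NaHCO3, CH2Cl2, 0 °C → rt; used crude
Reagents that add atoms: none
Why: Dess–Martin oxidation of a primary alcohol under buffered, non-basic conditions, so that the α-benzyloxy aldehyde is not epimerized at C7.

Step 8
Reactants: 13 prop-2-en-1-ol
Product: 14 3-(methoxymethoxy)prop-1-ene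
Conditions: MeOCH2Cl, iPr2NEt, CH2Cl2, 0 °C → rt
Reagents that add atoms: chloromethyl methyl ether, COCCl
Why: Acetal protection of a primary alcohol by alkylation with an α-chloro ether.

Step 9
Reactants: 12 (2R,3S)-2-(benzyloxy)-3-[2,6-bis(benzyloxy)-4-{[tri(propan-2-yl)silyl]oxy}phenyl]-3-phenylpropanal; 14 3-(methoxymethoxy)prop-1-ene
Product: 16 (1S,2R,3S,4S)-2-(benzyloxy)-1-[2,6-bis(benzyloxy)-4-{[tri(propan-2-yl)silyl]oxy}phenyl]-4-(methoxymethoxy)-1-phenylhex-5-en-3-ol, via allylborane 15 (not isolated)
Conditions: 14, sec-BuLi, THF, −78 °C; (+)-Ipc2BOMe; BF3·OEt2; then 12, −78 °C → rt; NaBO3·4H2O, THF/H2O, rt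
Reagents that add atoms: none
Why: Brown γ-alkoxyallylboration; the (Z)-allylborane 15 reacts through a chair six-membered transition state, which gives the syn C5/C6 relationship, and the isopinocampheyl groups derived from (−)-α-pinene direct the allyl unit to the re face of the aldehyde, which gives the C6 configuration of 27 (O6 syn to O7) against the Felkin–Anh preference of the α-alkoxy aldehyde. Perborate is used for the oxidative work-up to spare the aryl silyl ether.

Step 10
Reactants: 16 (1S,2R,3S,4S)-2-(benzyloxy)-1-[2,6-bis(benzyloxy)-4-{[tri(propan-2-yl)silyl]oxy}phenyl]-4-(methoxymethoxy)-1-phenylhex-5-en-3-ol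
Product: 17 3,5-bis(benzyloxy)-4-[(1S,2R,3S,4S)-2-(benzyloxy)-3-hydroxy-4-(methoxymethoxy)-1-phenylhex-5-en-1-yl]phenol
Conditions: Bu4NF, AcOH, THF, 0 °C
Reagents that add atoms: none
Why: Fluoride cleavage of the aryl silyl ether; the acetic acid buffer keeps the liberated phenol protonated, and benzyl ethers and the acetal are inert.

Step 11
Reactants: 17 3,5-bis(benzyloxy)-4-[(1S,2R,3S,4S)-2-(benzyloxy)-3-hydroxy-4-(methoxymethoxy)-1-phenylhex-5-en-1-yl]phenol; 18 ethyl (3R)-3-hydroxy-3-phenylpropanoate
Product: 19 ethyl (3S)-3-{3,5-bis(benzyloxy)-4-[(1S,2R,3S,4S)-2-(benzyloxy)-3-hydroxy-4-(methoxymethoxy)-1-phenylhex-5-en-1-yl]phenoxy}-3-phenylpropanoate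
Conditions: 18 (2 equiv), PPh3, DIAD, PhMe, 0 °C → rt
Reagents that add atoms: none
Why: Mitsunobu etherification; the unhindered phenol is alkylated at the benzylic carbon of 18 with inversion, which gives the (S) ether that becomes C2'. The C6 hydroxyl of 17, flanked by two branched oxygenated carbons, should be too hindered to be activated at a comparable rate.

Step 12
Reactants: 19 ethyl (3S)-3-{3,5-bis(benzyloxy)-4-[(1S,2R,3S,4S)-2-(benzyloxy)-3-hydroxy-4-(methoxymethoxy)-1-phenylhex-5-en-1-yl]phenoxy}-3-phenylpropanoate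
Product: 20 (3S)-3-{3,5-bis(benzyloxy)-4-[(1S,2R,3S,4S)-2-(benzyloxy)-3-hydroxy-4-(methoxymethoxy)-1-phenylhex-5-en-1-yl]phenoxy}-3-phenylpropanoic acid
Conditions: LiOH, THF/H2O, 0 °C → rt; then 1 M HCl to pH 4, 0 °C
Reagents that add atoms: lithium hydroxide, [Li+].[OH-]
Why: Saponification of the only ester present; hydroxide attacks the ester carbonyl faster than it deprotonates the α-carbon, so the β-aryloxy group should not be eliminated.

Step 13
Reactants: 20 (3S)-3-{3,5-bis(benzyloxy)-4-[(1S,2R,3S,4S)-2-(benzyloxy)-3-hydroxy-4-(methoxymethoxy)-1-phenylhex-5-en-1-yl]phenoxy}-3-phenylpropanoic acid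
Product: 23 (2S)-5,7-bis(benzyloxy)-6-[(1S,2R,3S,4S)-2-(benzyloxy)-3-hydroxy-4-(methoxymethoxy)-1-phenylhex-5-en-1-yl]-2-phenyl-2,3-dihydro-4H-chromen-4-one, via mixed anhydride 21 (not isolated), via flavanone trifluoroacetate 22 (not isolated)
Conditions: (CF3CO)2O (2.5 equiv), CH2Cl2, 0 °C → rt; then NaHCO3, MeOH, 0 °C
Reagents that add atoms: none
Why: Intramolecular Friedel–Crafts acylation through the mixed trifluoroacetic anhydride; the position attacked is ortho to the ether oxygen and ortho/para to the two benzyloxy groups, so no Lewis acid is needed, and the two free positions are equivalent. The C6 hydroxyl is trifluoroacetylated in passing and freed again by bicarbonate methanolysis; C2' is not involved.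

Step 14
Reactants: 23 (2S)-5,7-bis(benzyloxy)-6-[(1S,2R,3S,4S)-2-(benzyloxy)-3-hydroxy-4-(methoxymethoxy)-1-phenylhex-5-en-1-yl]-2-phenyl-2,3-dihydro-4H-chromen-4-one; 24 prop-2-enoyl chloride
Product: 25 (3S,4S,5R,6S)-5-(benzyloxy)-6-[(2S)-5,7-bis(benzyloxy)-4-oxo-2-phenyl-3,4-dihydro-2H-chromen-6-yl]-3-(methoxymethoxy)-6-phenylhex-1-en-4-yl prop-2-enoate
Conditions: 24 (3 equiv), iPr2NEt, DMAP (cat.), CH2Cl2, −20 → 0 °C
Reagents that add atoms: none
Why: Acylation of a secondary alcohol with an acid chloride; a hindered amine at low temperature should neither open the flavanone nor add to the acrylate.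

Step 15
Reactants: 25 (3S,4S,5R,6S)-5-(benzyloxy)-6-[(2S)-5,7-bis(benzyloxy)-4-oxo-2-phenyl-3,4-dihydro-2H-chromen-6-yl]-3-(methoxymethoxy)-6-phenylhex-1-en-4-yl prop-2-enoate
Product: 26 (5S,6S)-6-{(1R,2S)-1-(benzyloxy)-2-[(2S)-5,7-bis(benzyloxy)-4-oxo-2-phenyl-3,4-dihydro-2H-chromen-6-yl]-2-phenylethyl}-5-(methoxymethoxy)-5,6-dihydro-2H-pyran-2-one
Conditions: second-generation Grubbs catalyst RuCl2(=CHPh)(PCy3)(H2IMes) (10 mol %), CH2Cl2 (5 mM), 40 °C
Reagents that add atoms: none
Why: Ring-closing metathesis of an acrylate with an allylic-ether terminal alkene to the α,β-unsaturated δ-lactone; the catalyst should load on the electron-richer terminal alkene, and the six-membered ring enforces the cis C3=C4 bond.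

Step 16
Reactants: 26 (5S,6S)-6-{(1R,2S)-1-(benzyloxy)-2-[(2S)-5,7-bis(benzyloxy)-4-oxo-2-phenyl-3,4-dihydro-2H-chromen-6-yl]-2-phenylethyl}-5-(methoxymethoxy)-5,6-dihydro-2H-pyran-2-one
Product: 27 (5S,6R)-6-{(1R,2S)-2-[(2S)-5,7-dihydroxy-4-oxo-2-phenyl-3,4-dihydro-2H-chromen-6-yl]-1-hydroxy-2-phenylethyl}-5-hydroxy-5,6-dihydro-2H-pyran-2-one
Conditions: BCl3, pentamethylbenzene, CH2Cl2, −78 → −40 °C; MeOH quench
Reagents that add atoms: none
Why: Lewis-acid cleavage of the three benzyl ethers (the benzyl cations are trapped by pentamethylbenzene) and of the methoxymethyl acetal; the conditions are neither reducing nor basic, so the enoate, the lactone and C2' should be left alone.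

## Compound list

1 | 2,4,6-trihydroxybenzophenone | O=C(c1ccccc1)c1c(O)cc(O)cc1O | starting material
2 | (2,6-dihydroxy-4-{[tri(propan-2-yl)silyl]oxy}phenyl)(phenyl)methanone | O=C(c1ccccc1)c1c(O)cc(O[Si](C(C)C)(C(C)C)C(C)C)cc1O | intermediate
3 | [2-(benzyloxy)-6-hydroxy-4-{[tri(propan-2-yl)silyl]oxy}phenyl](phenyl)methanone | O=C(c1ccccc1)c1c(O)cc(O[Si](C(C)C)(C(C)C)C(C)C)cc1OCc1ccccc1 | intermediate
4 | (±)-3-(benzyloxy)-2-[hydroxy(phenyl)methyl]-5-{[tri(propan-2-yl)silyl]oxy}phenol | OC(c1ccccc1)c1c(O)cc(O[Si](C(C)C)(C(C)C)C(C)C)cc1OCc1ccccc1 | intermediate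
5 | benzyloxyacetyl chloride | O=C(Cl)COCc1ccccc1 | starting material
6 | (±)-tert-butyl 3-(benzyloxy)-2-[hydroxy(phenyl)methyl]-5-{[tri(propan-2-yl)silyl]oxy}phenyl carbonate | OC(c1ccccc1)c1c(OC(=O)OC(C)(C)C)cc(O[Si](C(C)C)(C(C)C)C(C)C)cc1OCc1ccccc1 | intermediate
7 | (6Z)-6-benzylidene-5-(benzyloxy)-3-{[tri(propan-2-yl)silyl]oxy}cyclohexa-2,4-dien-1-one | O=C1C=C(O[Si](C(C)C)(C(C)C)C(C)C)C=C(OCc2ccccc2)/C1=C/c1ccccc1 | intermediate
8 | (3S,4S)-3,5-bis(benzyloxy)-4-phenyl-7-{[tri(propan-2-yl)silyl]oxy}-3,4-dihydro-2H-chromen-2-one (cis) | O=C1[C@@H](OCc2ccccc2)[C@@H](c2ccccc2)c2c(OCc3ccccc3)cc(O[Si](C(C)C)(C(C)C)C(C)C)cc2O1 | intermediate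
9 | (3R,4S)-3,5-bis(benzyloxy)-4-phenyl-7-{[tri(propan-2-yl)silyl]oxy}-3,4-dihydro-2H-chromen-2-one (trans) | O=C1[C@H](OCc2ccccc2)[C@@H](c2ccccc2)c2c(OCc3ccccc3)cc(O[Si](C(C)C)(C(C)C)C(C)C)cc2O1 | intermediate
10 | (2R,3S)-2-(benzyloxy)-3-[2-(benzyloxy)-6-hydroxy-4-{[tri(propan-2-yl)silyl]oxy}phenyl]-3-phenylpropan-1-ol | OC[C@H](OCc2ccccc2)[C@@H](c2ccccc2)c2c(OCc3ccccc3)cc(O[Si](C(C)C)(C(C)C)C(C)C)cc2O | intermediate
11 | (2R,3S)-2-(benzyloxy)-3-[2,6-bis(benzyloxy)-4-{[tri(propan-2-yl)silyl]oxy}phenyl]-3-phenylpropan-1-ol | OC[C@H](OCc2ccccc2)[C@@H](c2ccccc2)c2c(OCc3ccccc3)cc(O[Si](C(C)C)(C(C)C)C(C)C)cc2OCc2ccccc2 | intermediate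
12 | (2R,3S)-2-(benzyloxy)-3-[2,6-bis(benzyloxy)-4-{[tri(propan-2-yl)silyl]oxy}phenyl]-3-phenylpropanal | O=C[C@H](OCc2ccccc2)[C@@H](c2ccccc2)c2c(OCc3ccccc3)cc(O[Si](C(C)C)(C(C)C)C(C)C)cc2OCc2ccccc2 | intermediate
13 | prop-2-en-1-ol | C=CCO | starting material
14 | 3-(methoxymethoxy)prop-1-ene | C=CCOCOC | intermediate
15 | [(2Z)-3-(methoxymethoxy)prop-2-en-1-yl]bis[(1S,2R,3S,5S)-2,6,6-trimethylbicyclo[3.1.1]heptan-3-yl]borane | COCO/C=C\CB([C@H]1C[C@H]2C[C@@H]([C@@H]1C)C2(C)C)[C@H]1C[C@H]2C[C@@H]([C@@H]1C)C2(C)C | intermediate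
16 | (1S,2R,3S,4S)-2-(benzyloxy)-1-[2,6-bis(benzyloxy)-4-{[tri(propan-2-yl)silyl]oxy}phenyl]-4-(methoxymethoxy)-1-phenylhex-5-en-3-ol | C=C[C@H](OCOC)[C@@H](O)[C@H](OCc1ccccc1)[C@@H](c1ccccc1)c1c(OCc2ccccc2)cc(O[Si](C(C)C)(C(C)C)C(C)C)cc1OCc1ccccc1 | intermediate
17 | 3,5-bis(benzyloxy)-4-[(1S,2R,3S,4S)-2-(benzyloxy)-3-hydroxy-4-(methoxymethoxy)-1-phenylhex-5-en-1-yl]phenol | C=C[C@H](OCOC)[C@@H](O)[C@H](OCc1ccccc1)[C@@H](c1ccccc1)c1c(OCc2ccccc2)cc(O)cc1OCc1ccccc1 | intermediate
18 | ethyl (3R)-3-hydroxy-3-phenylpropanoate | CCOC(=O)C[C@@H](O)c1ccccc1 | starting material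
19 | ethyl (3S)-3-{3,5-bis(benzyloxy)-4-[(1S,2R,3S,4S)-2-(benzyloxy)-3-hydroxy-4-(methoxymethoxy)-1-phenylhex-5-en-1-yl]phenoxy}-3-phenylpropanoate | C=C[C@H](OCOC)[C@@H](O)[C@H](OCc1ccccc1)[C@@H](c1ccccc1)c1c(OCc2ccccc2)cc(O[C@@H](CC(=O)OCC)c2ccccc2)cc1OCc1ccccc1 | intermediate
20 | (3S)-3-{3,5-bis(benzyloxy)-4-[(1S,2R,3S,4S)-2-(benzyloxy)-3-hydroxy-4-(methoxymethoxy)-1-phenylhex-5-en-1-yl]phenoxy}-3-phenylpropanoic acid | C=C[C@H](OCOC)[C@@H](O)[C@H](OCc1ccccc1)[C@@H](c1ccccc1)c1c(OCc2ccccc2)cc(O[C@@H](CC(=O)O)c2ccccc2)cc1OCc1ccccc1 | intermediate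
21 | (3S)-3-{3,5-bis(benzyloxy)-4-[(1S,2R,3S,4S)-2-(benzyloxy)-4-(methoxymethoxy)-1-phenyl-3-(trifluoroacetoxy)hex-5-en-1-yl]phenoxy}-3-phenylpropanoic trifluoroacetic anhydride | C=C[C@H](OCOC)[C@@H](OC(=O)C(F)(F)F)[C@H](OCc1ccccc1)[C@@H](c1ccccc1)c1c(OCc2ccccc2)cc(O[C@@H](CC(=O)OC(=O)C(F)(F)F)c2ccccc2)cc1OCc1ccccc1 | intermediate
22 | (1S,2R,3S,4S)-2-(benzyloxy)-1-[(2S)-5,7-bis(benzyloxy)-4-oxo-2-phenyl-3,4-dihydro-2H-chromen-6-yl]-4-(methoxymethoxy)-1-phenylhex-5-en-3-yl trifluoroacetate | C=C[C@H](OCOC)[C@@H](OC(=O)C(F)(F)F)[C@H](OCc1ccccc1)[C@@H](c1ccccc1)c1c(OCc2ccccc2)cc2c(c1OCc1ccccc1)C(=O)C[C@@H](c1ccccc1)O2 | intermediate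
23 | (2S)-5,7-bis(benzyloxy)-6-[(1S,2R,3S,4S)-2-(benzyloxy)-3-hydroxy-4-(methoxymethoxy)-1-phenylhex-5-en-1-yl]-2-phenyl-2,3-dihydro-4H-chromen-4-one | C=C[C@H](OCOC)[C@@H](O)[C@H](OCc1ccccc1)[C@@H](c1ccccc1)c1c(OCc2ccccc2)cc2c(c1OCc1ccccc1)C(=O)C[C@@H](c1ccccc1)O2 | intermediate
24 | prop-2-enoyl chloride | C=CC(=O)Cl | starting material
25 | (3S,4S,5R,6S)-5-(benzyloxy)-6-[(2S)-5,7-bis(benzyloxy)-4-oxo-2-phenyl-3,4-dihydro-2H-chromen-6-yl]-3-(methoxymethoxy)-6-phenylhex-1-en-4-yl prop-2-enoate | C=C[C@H](OCOC)[C@@H](OC(=O)C=C)[C@H](OCc1ccccc1)[C@@H](c1ccccc1)c1c(OCc2ccccc2)cc2c(c1OCc1ccccc1)C(=O)C[C@@H](c1ccccc1)O2 | intermediate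
26 | (5S,6S)-6-{(1R,2S)-1-(benzyloxy)-2-[(2S)-5,7-bis(benzyloxy)-4-oxo-2-phenyl-3,4-dihydro-2H-chromen-6-yl]-2-phenylethyl}-5-(methoxymethoxy)-5,6-dihydro-2H-pyran-2-one | O=C1C=C[C@H](OCOC)[C@H]([C@H](OCc2ccccc2)[C@@H](c2ccccc2)c2c(OCc3ccccc3)cc3c(c2OCc2ccccc2)C(=O)C[C@@H](c2ccccc2)O3)O1 | intermediate
27 | (5S,6R)-6-{(1R,2S)-2-[(2S)-5,7-dihydroxy-4-oxo-2-phenyl-3,4-dihydro-2H-chromen-6-yl]-1-hydroxy-2-phenylethyl}-5-hydroxy-5,6-dihydro-2H-pyran-2-one | O=C1C=C[C@H](O)[C@H]([C@H](O)[C@@H](c2ccccc2)c2c(O)cc3c(c2O)C(=O)C[C@@H](c2ccccc2)O3)O1 | target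

## Step count and least certain steps

Total: 16 steps. Longest linear sequence: 15 steps (steps 1–7 and 9–16, from 1 to 27); step 8 is a one-step side branch that prepares 14.

**Step 4 (key step, proposed new method).**
- Risk: the α-alkoxy azolium enolate may be consumed before it meets the quinone methide (ketene dimerization, O-acylation of the phenoxide or of the alcohol released from the carbonate), since this enolate has not been used in the annulation. Facial selection at C8 may also be weak, because the methide carbon with its peri benzyloxy neighbour is more hindered than usual. The silyl group may be lost while 7 is a vinylogous silyl ester.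
- Fallback (known chemistry), from ketone 3, returning at 9: heating 3 with (triphenylphosphoranylidene)ketene in toluene (ester formation at the phenol, then intramolecular Wittig reaction) should give the coumarin 5-(benzyloxy)-4-phenyl-7-{[tri(propan-2-yl)silyl]oxy}-2H-chromen-2-one F1. Copper hydride conjugate reduction (Cu(OAc)2, DTBM-SEGPHOS in the antipode that gives 4S, polymethylhydrosiloxane, t-BuOH, PhMe) should give (4S)-5-(benzyloxy)-4-phenyl-7-{[tri(propan-2-yl)silyl]oxy}-3,4-dihydro-2H-chromen-2-one F2. Its sodium enolate (NaN(SiMe3)2, THF, −78 °C) is hydroxylated by 2-(phenylsulfonyl)-3-phenyloxaziridine on the face away from the C4 phenyl group to give (3R,4S)-5-(benzyloxy)-3-hydroxy-4-phenyl-7-{[tri(propan-2-yl)silyl]oxy}-3,4-dihydro-2H-chromen-2-one F3. Benzyl 2,2,2-trichloroacetimidate with catalytic TfOH then gives 9.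

**Step 9.**
- Risk: poor facial selectivity in a mismatched case, since the reagent must override the Felkin–Anh preference of the α-benzyloxy aldehyde. The hindered aldehyde may also react slowly enough to epimerize at C7.
- Fallback, from 12 and 14, returning at 16: substrate control by chelation instead of reagent control. Lithiation of 14 (sec-BuLi, THF, −78 °C) and quenching with Bu3SnCl gives tributyl[(2Z)-3-(methoxymethoxy)prop-2-en-1-yl]stannane F4. With MgBr2·OEt2 in CH2Cl2 at −78 °C the aldehyde oxygen and the O7 benzyl ether of 12 are chelated. F4 then attacks the same re face (Cram chelate, matched) through an open transition state that gives syn C5/C6, and the product is 16 itself.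

**Step 11.**
- Risk: competition for activation. The betaine may dehydrate 18 to the cinnamate or engage the C6 hydroxyl of 17, and ionization at the benzylic carbon would erode the configuration of C2'.
- Fallback, from 16, returning at 20: the C6 hydroxyl is masked first. Acetylation (Ac2O, DMAP, Et3N) gives (1S,2R,3S,4S)-2-(benzyloxy)-1-[2,6-bis(benzyloxy)-4-{[tri(propan-2-yl)silyl]oxy}phenyl]-4-(methoxymethoxy)-1-phenylhex-5-en-3-yl acetate F5. Bu4NF/AcOH gives (1S,2R,3S,4S)-2-(benzyloxy)-1-[2,6-bis(benzyloxy)-4-hydroxyphenyl]-4-(methoxymethoxy)-1-phenylhex-5-en-3-yl acetate F6. Mitsunobu reaction with 18 gives ethyl (3S)-3-{4-[(1S,2R,3S,4S)-3-(acetyloxy)-2-(benzyloxy)-4-(methoxymethoxy)-1-phenylhex-5-en-1-yl]-3,5-bis(benzyloxy)phenoxy}-3-phenylpropanoate F7. LiOH cleaves both esters to give 20.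

**Step 13.**
- Risk: the acid set free may cleave the acetal on O5 or ionize the benzylic C2'–O bond (loss of configuration at C2'), and trifluoroacetylation of ring A may compete with ring closure.
- Fallback, from ester 19, returning at 23: anionic closure of the same bond (Parham cyclization). N-Bromosuccinimide (MeCN, 0 °C) brominates one of the two equivalent ring positions to give ethyl (3S)-3-{3,5-bis(benzyloxy)-4-[(1S,2R,3S,4S)-2-(benzyloxy)-3-hydroxy-4-(methoxymethoxy)-1-phenylhex-5-en-1-yl]-2-bromophenoxy}-3-phenylpropanoate F8. n-BuLi (2.2 equiv, THF, −100 °C) deprotonates the hydroxyl and exchanges bromine for lithium, and the aryllithium closes onto the ester to give 23 after work-up.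

**Step 16.**
- Risk: the hindered secondary benzyl ether on O7 may need more forcing conditions than the finished lactone tolerates (chloride addition to the enoate, elimination across C5–C6 once the Lewis acid binds the lactone carbonyl and the C5 acetal).
- Fallback, from acrylate 25, returning at 27: the deprotection is run before the lactone exists. BCl3/pentamethylbenzene on 25 gives (3S,4R,5R,6S)-6-[(2S)-5,7-dihydroxy-4-oxo-2-phenyl-3,4-dihydro-2H-chromen-6-yl]-3,5-dihydroxy-6-phenylhex-1-en-4-yl prop-2-enoate F9. Ring-closing metathesis with the second-generation Grubbs catalyst RuCl2(=CHPh)(PCy3)(H2IMes), which tolerates free hydroxyls and phenols, then gives 27.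

## Further compounds

F1 | step 4 | 5-(benzyloxy)-4-phenyl-7-{[tri(propan-2-yl)silyl]oxy}-2H-chromen-2-one | O=C1C=C(c2ccccc2)c2c(OCc3ccccc3)cc(O[Si](C(C)C)(C(C)C)C(C)C)cc2O1
F2 | step 4 | (4S)-5-(benzyloxy)-4-phenyl-7-{[tri(propan-2-yl)silyl]oxy}-3,4-dihydro-2H-chromen-2-one | O=C1C[C@@H](c2ccccc2)c2c(OCc3ccccc3)cc(O[Si](C(C)C)(C(C)C)C(C)C)cc2O1
F3 | step 4 | (3R,4S)-5-(benzyloxy)-3-hydroxy-4-phenyl-7-{[tri(propan-2-yl)silyl]oxy}-3,4-dihydro-2H-chromen-2-one | O=C1[C@H](O)[C@@H](c2ccccc2)c2c(OCc3ccccc3)cc(O[Si](C(C)C)(C(C)C)C(C)C)cc2O1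
F4 | step 9 | tributyl[(2Z)-3-(methoxymethoxy)prop-2-en-1-yl]stannane | CCCC[Sn](CCCC)(CCCC)C/C=C\OCOC
F5 | step 11 | (1S,2R,3S,4S)-2-(benzyloxy)-1-[2,6-bis(benzyloxy)-4-{[tri(propan-2-yl)silyl]oxy}phenyl]-4-(methoxymethoxy)-1-phenylhex-5-en-3-yl acetate | C=C[C@H](OCOC)[C@@H](OC(C)=O)[C@H](OCc1ccccc1)[C@@H](c1ccccc1)c1c(OCc2ccccc2)cc(O[Si](C(C)C)(C(C)C)C(C)C)cc1OCc1ccccc1
F6 | step 11 | (1S,2R,3S,4S)-2-(benzyloxy)-1-[2,6-bis(benzyloxy)-4-hydroxyphenyl]-4-(methoxymethoxy)-1-phenylhex-5-en-3-yl acetate | C=C[C@H](OCOC)[C@@H](OC(C)=O)[C@H](OCc1ccccc1)[C@@H](c1ccccc1)c1c(OCc2ccccc2)cc(O)cc1OCc1ccccc1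
F7 | step 11 | ethyl (3S)-3-{4-[(1S,2R,3S,4S)-3-(acetyloxy)-2-(benzyloxy)-4-(methoxymethoxy)-1-phenylhex-5-en-1-yl]-3,5-bis(benzyloxy)phenoxy}-3-phenylpropanoate | C=C[C@H](OCOC)[C@@H](OC(C)=O)[C@H](OCc1ccccc1)[C@@H](c1ccccc1)c1c(OCc2ccccc2)cc(O[C@@H](CC(=O)OCC)c2ccccc2)cc1OCc1ccccc1
F8 | step 13 | ethyl (3S)-3-{3,5-bis(benzyloxy)-4-[(1S,2R,3S,4S)-2-(benzyloxy)-3-hydroxy-4-(methoxymethoxy)-1-phenylhex-5-en-1-yl]-2-bromophenoxy}-3-phenylpropanoate | C=C[C@H](OCOC)[C@@H](O)[C@H](OCc1ccccc1)[C@@H](c1ccccc1)c1c(OCc2ccccc2)cc(O[C@@H](CC(=O)OCC)c2ccccc2)c(Br)c1OCc1ccccc1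
F9 | step 16 | (3S,4R,5R,6S)-6-[(2S)-5,7-dihydroxy-4-oxo-2-phenyl-3,4-dihydro-2H-chromen-6-yl]-3,5-dihydroxy-6-phenylhex-1-en-4-yl prop-2-enoate | C=C[C@H](O)[C@@H](OC(=O)C=C)[C@H](O)[C@@H](c1ccccc1)c1c(O)cc2c(c1O)C(=O)C[C@@H](c1ccccc1)O2
A1 | alternative 1 | furan-2-yl carbinol at C6 with O7 as tert-butyldimethylsilyl ether and the flavanone as 5',7'-diacetate (configuration as in 27) | c1coc(c1)[C@H]([C@H](O[Si](C)(C)C(C)(C)C)[C@@H](c1ccccc1)c1c(OC(C)=O)cc2c(c1OC(C)=O)C(=O)C[C@@H](c1ccccc1)O2)O
A2 | alternative 1 | 6-hydroxy-2H-pyran-3(6H)-one lactol (C2 hemiacetal, C5 ketone) with O7 silyl ether and flavanone diacetate | OC1C=CC(=O)[C@H]([C@H](O[Si](C)(C)C(C)(C)C)[C@@H](c2ccccc2)c2c(OC(C)=O)cc3c(c2OC(C)=O)C(=O)C[C@@H](c2ccccc2)O3)O1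
A3 | alternative 2 | (2R,3S)-2-(benzyloxy)-3-[(2S)-5,7-bis(benzyloxy)-4-oxo-2-phenyl-3,4-dihydro-2H-chromen-6-yl]-3-phenylpropanal | O=C[C@H](OCc1ccccc1)[C@@H](c1ccccc1)c1c(OCc2ccccc2)cc2c(c1OCc1ccccc1)C(=O)C[C@@H](c1ccccc1)O2
A4 | alternative 2 | (1Z,3E)-4-methoxy-2-[(trimethylsilyl)oxy]buta-1,3-dien-1-yl benzoate | CO/C=C/C(O[Si](C)(C)C)=C/OC(=O)c1ccccc1
A5 | alternative 2 | cis-5-(benzoyloxy)-6-substituted 2,3-dihydro-4H-pyran-4-one (lactone numbering) with O7, O5' and O7' benzyl ethers | C1=CC(=O)[C@H](OC(=O)c2ccccc2)[C@H]([C@H](OCc2ccccc2)[C@@H](c2ccccc2)c2c(OCc3ccccc3)cc3c(c2OCc2ccccc2)C(=O)C[C@@H](c2ccccc2)O3)O1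
A6 | alternative 3 | (3S)-3-aryloxy-3-phenylpropanoic acid carrying the complete lactone side chain, all four hydroxyls as tert-butyldimethylsilyl ethers | O=C1C=C[C@H](O[Si](C)(C)C(C)(C)C)[C@H]([C@H](O[Si](C)(C)C(C)(C)C)[C@@H](c2ccccc2)c2c(O[Si](C)(C)C(C)(C)C)cc(O[C@@H](CC(=O)O)c3ccccc3)cc2O[Si](C)(C)C(C)(C)C)O1
A7 | alternative 3 | tetrakis(tert-butyldimethylsilyl) ether of 27 | O=C1C=C[C@H](O[Si](C)(C)C(C)(C)C)[C@H]([C@H](O[Si](C)(C)C(C)(C)C)[C@@H](c2ccccc2)c2c(O[Si](C)(C)C(C)(C)C)cc3c(c2O[Si](C)(C)C(C)(C)C)C(=O)C[C@@H](c2ccccc2)O3)O1
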